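**Strategy.** The route rests on disconnecting the C5'–C6' bond of the cyclohexane ring (C1' bears the side chain, C2' the gem-dimethyl group, C3' a methyl group, C6' the exocyclic methylene). The C6'=CH2 unit is read as a former vinyl group on C1'. A cobalt-catalysed radical Heck-type cyclisation of an open-chain primary iodide (C5') onto that vinyl group closes the six-membered ring and leaves the exocyclic methylene in one operation. The precursor is an acyclic iodo-enyne that already carries both ring stereocentres: C1' from an iridium-catalysed allylation of an isobutyrate silyl ketene acetal, C3' from a copper hydride reduction. (R)-Citronellal supplies the side-chain stereocentre, farnesol the right half, and a copper-catalysed allylic substitution forms the quaternary carbon last.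

Key step: step 10

Remark: for every catalytic asymmetric step (4, 7, 15, 18) the ligand antipode is chosen so that the configuration drawn results; the sense of induction is assumed from the accepted models and would be confirmed on the first intermediate.

**Route**

Step 1
Reactants: 1 (R)-citronellal
Product: 3 (3R)-3,7-dimethyloct-6-en-1-yne, via enol nonaflate 2 (not isolated)
Conditions: C4F9SO2F, phosphazene base t-BuN=P(pyrrolidin-1-yl)3, DMF, −20 °C → rt
Reagents that add atoms: none
Why: The enolisable aldehyde is trapped as its alkenyl nonaflate and the phosphazene base eliminates nonaflate to the terminal alkyne (one-pot carbonyl-to-alkyne elimination through an enol sulfonate), which keeps both carbons of the CH2CHO unit and does not touch the C3 stereocentre.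

Step 2
Reactants: 3 (3R)-3,7-dimethyloct-6-en-1-yne
Product: 5 [(3R)-3,7-dimethyloct-6-en-1-yn-1-yl]tri(propan-2-yl)silane, via lithium acetylide 4 (not isolated)
Conditions: n-BuLi, THF, −78 °C; then i-Pr3SiOTf, −78 → 0 °C
Reagents that add atoms: triisopropylsilyl trifluoromethanesulfonate CC(C)[Si](OS(=O)(=O)C(F)(F)F)(C(C)C)C(C)C
Why: Deprotonation and C-silylation of the terminal alkyne (alkyne protection) makes this triple bond inert to the later homologation base, carboalumination, copper hydride and radical steps.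

Step 3
Reactants: 5 [(3R)-3,7-dimethyloct-6-en-1-yn-1-yl]tri(propan-2-yl)silane; 6 allyl methyl carbonate
Product: 7 methyl (2E,6R)-6-methyl-8-[tri(propan-2-yl)silyl]oct-2-en-7-yn-1-yl carbonate
Conditions: second-generation Hoveyda–Grubbs catalyst (5 mol %), 6 (3 equiv), CH2Cl2, 40 °C
Reagents that add atoms: none
Why: Olefin cross-metathesis exchanges the isopropylidene terminus for the allyl carbonate with loss of volatile isobutene; the E-alkene should be favoured and the bulky silylalkyne should not engage the ruthenium carbene.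

Step 4
Reactants: 7 methyl (2E,6R)-6-methyl-8-[tri(propan-2-yl)silyl]oct-2-en-7-yn-1-yl carbonate; 8 1-methoxy-2-methyl-1-(trimethylsilyloxy)prop-1-ene
Product: 9 methyl (3R,6R)-3-ethenyl-2,2,6-trimethyl-8-[tri(propan-2-yl)silyl]oct-7-ynoate
Conditions: [Ir(cod)Cl]2 (2 mol %), BINOL-derived bis(1-phenylethyl)amine phosphoramidite (4 mol %), n-PrNH2 (catalyst activation), THF, 50 °C
Reagents that add atoms: none
Why: Iridium-catalysed asymmetric allylic alkylation with a silyl ketene acetal: the tetrasubstituted enolate attacks the substituted terminus of the allyliridium complex, which gives the branched ester with the quaternary C2' and sets C1' (3R in 9) under control of the phosphoramidite.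

Step 5
Reactants: 9 methyl (3R,6R)-3-ethenyl-2,2,6-trimethyl-8-[tri(propan-2-yl)silyl]oct-7-ynoate
Product: 11 [(3R,6R)-6-ethenyl-3,7,7-trimethylnona-1,8-diyn-1-yl]tri(propan-2-yl)silane, via aldehyde 10 (not isolated)
Conditions: i-Bu2AlH (1.2 equiv), CH2Cl2, −78 °C; then MeOH, K2CO3, dimethyl (1-diazo-2-oxopropyl)phosphonate, −78 °C → rt
Reagents that add atoms: dimethyl (1-diazo-2-oxopropyl)phosphonate COP(=O)(OC)C(=[N+]=[N-])C(C)=O
Why: i-Bu2AlH should stop at the aldehyde stage of the hindered, non-enolisable ester, and Ohira–Bestmann homologation in the same flask adds the alkyne carbon that becomes C4'; the silyl-capped alkyne survives K2CO3/MeOH.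

Step 6
Reactants: 11 [(3R,6R)-6-ethenyl-3,7,7-trimethylnona-1,8-diyn-1-yl]tri(propan-2-yl)silane
Product: 13 methyl (2E,5R,8R)-5-ethenyl-3,4,4,8-tetramethyl-10-[tri(propan-2-yl)silyl]dec-2-en-9-ynoate, via alkenylalane 12 (not isolated)
Conditions: Me3Al (3 equiv), Cp2ZrCl2 (0.3 equiv), CH2Cl2, 0 °C → rt; then ClCO2Me, 0 °C → rt
Reagents that add atoms: trimethylaluminium C[Al](C)C; methyl chloroformate COC(=O)Cl
Why: Zirconocene-catalysed syn-methylalumination of the terminal alkyne puts methyl on the internal carbon (C3') and aluminium on the terminus, and acylation of the alkenylalane with retention gives the geometrically pure (E)-enoate.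

Step 7
Reactants: 13 methyl (2E,5R,8R)-5-ethenyl-3,4,4,8-tetramethyl-10-[tri(propan-2-yl)silyl]dec-2-en-9-ynoate
Product: 14 methyl (3S,5R,8R)-5-ethenyl-3,4,4,8-tetramethyl-10-[tri(propan-2-yl)silyl]dec-9-ynoate
Conditions: Cu(OAc)2·H2O (3 mol %), Josiphos ligand (S)-1-[(R)-2-(diphenylphosphino)ferrocenyl]ethyldi-tert-butylphosphine (3 mol %), (EtO)2MeSiH, t-BuOH, toluene, rt
Reagents that add atoms: none
Why: Copper hydride asymmetric conjugate reduction of the β,β-disubstituted enoate sets C3' (3S in 14) by ligand control, helped by the size difference between the tert-alkyl and methyl β-substituents, and should leave the isolated vinyl group alone.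

Step 8
Reactants: 14 methyl (3S,5R,8R)-5-ethenyl-3,4,4,8-tetramethyl-10-[tri(propan-2-yl)silyl]dec-9-ynoate
Product: 15 (3S,5R,8R)-5-ethenyl-3,4,4,8-tetramethyl-10-[tri(propan-2-yl)silyl]dec-9-yn-1-ol
Conditions: LiAlH4, Et2O, 0 °C
Reagents that add atoms: none
Why: Hydride reduction of the ester to the primary alcohol; neither the silylalkyne nor the vinyl group reacts at 0 °C.

Step 9
Reactants: 15 (3S,5R,8R)-5-ethenyl-3,4,4,8-tetramethyl-10-[tri(propan-2-yl)silyl]dec-9-yn-1-ol
Product: 16 [(3R,6R,8S)-6-ethenyl-10-iodo-3,7,7,8-tetramethyldec-1-yn-1-yl]tri(propan-2-yl)silane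
Conditions: I2, PPh3, imidazole, CH2Cl2, 0 °C → rt
Reagents that add atoms: iodine [I][I]
Why: Appel-type iodination of the unhindered primary alcohol gives the radical precursor at C5' without touching a stereocentre.

Step 10
Reactants: 16 [(3R,6R,8S)-6-ethenyl-10-iodo-3,7,7,8-tetramethyldec-1-yn-1-yl]tri(propan-2-yl)silane
Product: 17 {(3R)-3-methyl-5-[(1R,3S)-2,2,3-trimethyl-6-methylidenecyclohexyl]pent-1-yn-1-yl}tri(propan-2-yl)silane
Conditions: Ph3Sn–Co(dmgH)2(py) (15 mol %; dmgH = dimethylglyoximate monoanion), i-Pr2NEt (2 equiv), MeCN, blue LEDs, rt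
Reagents that add atoms: none
Why: Visible light homolyses the alkyl–cobalt bond of the alkylcobaloxime formed from the primary iodide and monovalent cobalt, the C5' radical adds to the internal carbon of the C1' vinyl group, and divalent cobalt takes up the resulting exocyclic primary radical and removes the only β-hydrogen (on C6') as hydridocobalt, which i-Pr2NEt deprotonates to close the cycle. The closest known reaction type is the cobaloxime- or palladium-catalysed intramolecular Heck-type cyclisation of unactivated alkyl iodides onto terminal alkenes. The cyclohexane ring is closed in the 6-exo-trig mode through a chair-like transition state. No new stereocentre is formed, since C6' ends sp2 and C1' and C3' are carried in unchanged (both equatorial in the product chair). The step needs 6-exo attack to outrun 1,5-hydrogen transfer from the allylic C1'–H and 7-endo attack, which the gem-dimethyl group on C2' and the branch on C3' should favour by compressing the chain (Thorpe–Ingold effect); the exocyclic position of the alkene is fixed because C6' carries the only hydrogen β to cobalt, and the silyl-capped alkyne is too remote and hindered to interfere.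

Step 11
Reactants: 17 {(3R)-3-methyl-5-[(1R,3S)-2,2,3-trimethyl-6-methylidenecyclohexyl]pent-1-yn-1-yl}tri(propan-2-yl)silane
Product: 18 (1R,3S)-2,2,3-trimethyl-6-methylidene-1-[(3R)-3-methylpent-4-yn-1-yl]cyclohexane
Conditions: n-Bu4NF, THF, 0 °C → rt
Reagents that add atoms: none
Why: Fluoride-mediated desilylation frees the terminal alkyne needed for hydroalumination; nothing else in the hydrocarbon is fluoride-sensitive.

Step 12
Reactants: 19 (2E,6E)-farnesol
Product: 20 (2E,6E)-farnesyl acetate
Conditions: Ac2O, pyridine, DMAP (cat.), CH2Cl2, rt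
Reagents that add atoms: acetic anhydride CC(=O)OC(C)=O
Why: Acetylation protects the allylic alcohol and deactivates the 2,3-alkene toward the allylic oxidation that follows.

Step 13
Reactants: 20 (2E,6E)-farnesyl acetate
Product: 21 (2E,6E,10E)-12-hydroxy-3,7,11-trimethyldodeca-2,6,10-trien-1-yl acetate
Conditions: SeO2 (10 mol %), t-BuOOH, salicylic acid (10 mol %), CH2Cl2, rt
Reagents that add atoms: tert-butyl hydroperoxide CC(C)(C)OO
Why: Selenium dioxide allylic oxidation (ene reaction then [2,3]-sigmatropic shift) should pick the (E)-methyl group of the terminal, most electron-rich trisubstituted alkene and give the (E)-allylic alcohol.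

Step 14
Reactants: 21 (2E,6E,10E)-12-hydroxy-3,7,11-trimethyldodeca-2,6,10-trien-1-yl acetate
Product: 22 (2E,6E,10E)-12-chloro-3,7,11-trimethyldodeca-2,6,10-trien-1-yl acetate
Conditions: NCS, Me2S, CH2Cl2, −30 → 0 °C
Reagents that add atoms: N-chlorosuccinimide O=C1CCC(=O)N1Cl
Why: Corey–Kim chlorination converts the primary allylic alcohol into the chloride by SN2 displacement of the alkoxysulfonium ion, without allylic transposition.

Step 15
Reactants: 22 (2E,6E,10E)-12-chloro-3,7,11-trimethyldodeca-2,6,10-trien-1-yl acetate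
Product: 23 (2E,6E,10S)-3,7,10,11-tetramethyldodeca-2,6,11-trien-1-yl acetate
Conditions: copper thiophene-2-carboxylate (CuTC, 3 mol %), chiral BINOL-derived phosphoramidite (3.3 mol %), MeMgBr (1.2 equiv, slow addition), CH2Cl2, −78 °C
Reagents that add atoms: methylmagnesium bromide C[Mg]Br
Why: Copper-catalysed asymmetric allylic alkylation (SN2') of the 2-methyl-substituted allylic chloride delivers methyl to C10 with transposition of the alkene to the 1,1-disubstituted terminus, the ligand setting 10S; at −78 °C the allylic acetate should not compete.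

Step 16
Reactants: 23 (2E,6E,10S)-3,7,10,11-tetramethyldodeca-2,6,11-trien-1-yl acetate
Product: 24 (2E,6E,10S)-3,7,10,11-tetramethyldodeca-2,6,11-trien-1-ol
Conditions: K2CO3, MeOH, rt
Reagents that add atoms: none
Why: Base-catalysed transesterification removes the acetate without affecting the alkenes or the C10 stereocentre.

Step 17
Reactants: 24 (2E,6E,10S)-3,7,10,11-tetramethyldodeca-2,6,11-trien-1-ol
Product: 25 diethyl (2E,6E,10S)-3,7,10,11-tetramethyldodeca-2,6,11-trien-1-yl phosphate
Conditions: ClP(O)(OEt)2, pyridine, DMAP (cat.), CH2Cl2, 0 °C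
Reagents that add atoms: diethyl chlorophosphate CCOP(=O)(Cl)OCC
Why: O-Phosphorylation gives the allylic phosphate, the leaving group required for the copper-catalysed SN2' substitution.

Step 18
Reactants: 18 (1R,3S)-2,2,3-trimethyl-6-methylidene-1-[(3R)-3-methylpent-4-yn-1-yl]cyclohexane; 25 diethyl (2E,6E,10S)-3,7,10,11-tetramethyldodeca-2,6,11-trien-1-yl phosphate
Product: 27 target hydrocarbon CNP0293684.4, via alkenylalane 26 (not isolated)
Conditions: i-Bu2AlH (1.0 equiv), hexanes, 55 °C; then 25, chiral sulfonate-bearing imidazolinium salt (2.5 mol %), CuCl2·2H2O (5 mol %), THF, −15 °C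
Reagents that add atoms: none
Why: Syn-hydroalumination of the terminal alkyne gives the (E)-alkenylalane, and N-heterocyclic carbene–copper-catalysed enantioselective allylic substitution (SN2') on the (E)-trisubstituted allylic phosphate forms the quaternary carbon bearing methyl, vinyl and the E-alkene, its S configuration set by the chiral carbene ligand.

**Compound list**

1 | (R)-citronellal, (3R)-3,7-dimethyloct-6-enal | O=CC[C@H](C)CCC=C(C)C | starting material
2 | (3R)-3,7-dimethylocta-1,6-dien-1-yl nonafluorobutane-1-sulfonate, E/Z mixture, not isolated | FC(F)(F)C(F)(F)C(F)(F)C(F)(F)S(=O)(=O)OC=C[C@H](C)CCC=C(C)C | intermediate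
3 | (3R)-3,7-dimethyloct-6-en-1-yne | C#C[C@H](C)CCC=C(C)C | intermediate
4 | lithium acetylide of 3, not isolated | [Li]C#C[C@H](C)CCC=C(C)C | intermediate
5 | [(3R)-3,7-dimethyloct-6-en-1-yn-1-yl]tri(propan-2-yl)silane | CC(C)[Si](C(C)C)(C(C)C)C#C[C@H](C)CCC=C(C)C | intermediate
6 | allyl methyl carbonate | C=CCOC(=O)OC | starting material
7 | methyl (2E,6R)-6-methyl-8-[tri(propan-2-yl)silyl]oct-2-en-7-yn-1-yl carbonate | CC(C)[Si](C(C)C)(C(C)C)C#C[C@H](C)CC/C=C/COC(=O)OC | intermediate
8 | 1-methoxy-2-methyl-1-(trimethylsilyloxy)prop-1-ene | COC(O[Si](C)(C)C)=C(C)C | starting material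
9 | methyl (3R,6R)-3-ethenyl-2,2,6-trimethyl-8-[tri(propan-2-yl)silyl]oct-7-ynoate | CC(C)[Si](C(C)C)(C(C)C)C#C[C@H](C)CC[C@H](C=C)C(C)(C)C(=O)OC | intermediate
10 | (3R,6R)-3-ethenyl-2,2,6-trimethyl-8-[tri(propan-2-yl)silyl]oct-7-ynal, not isolated | CC(C)[Si](C(C)C)(C(C)C)C#C[C@H](C)CC[C@H](C=C)C(C)(C)C=O | intermediate
11 | [(3R,6R)-6-ethenyl-3,7,7-trimethylnona-1,8-diyn-1-yl]tri(propan-2-yl)silane | CC(C)[Si](C(C)C)(C(C)C)C#C[C@H](C)CC[C@H](C=C)C(C)(C)C#C | intermediate
12 | (E)-alkenyl(dimethyl)alane from 11, not isolated | CC(C)[Si](C(C)C)(C(C)C)C#C[C@H](C)CC[C@H](C=C)C(C)(C)/C(C)=C/[Al](C)C | intermediate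
13 | methyl (2E,5R,8R)-5-ethenyl-3,4,4,8-tetramethyl-10-[tri(propan-2-yl)silyl]dec-2-en-9-ynoate | CC(C)[Si](C(C)C)(C(C)C)C#C[C@H](C)CC[C@H](C=C)C(C)(C)/C(C)=C/C(=O)OC | intermediate
14 | methyl (3S,5R,8R)-5-ethenyl-3,4,4,8-tetramethyl-10-[tri(propan-2-yl)silyl]dec-9-ynoate | CC(C)[Si](C(C)C)(C(C)C)C#C[C@H](C)CC[C@H](C=C)C(C)(C)[C@@H](C)CC(=O)OC | intermediate
15 | (3S,5R,8R)-5-ethenyl-3,4,4,8-tetramethyl-10-[tri(propan-2-yl)silyl]dec-9-yn-1-ol | CC(C)[Si](C(C)C)(C(C)C)C#C[C@H](C)CC[C@H](C=C)C(C)(C)[C@@H](C)CCO | intermediate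
16 | [(3R,6R,8S)-6-ethenyl-10-iodo-3,7,7,8-tetramethyldec-1-yn-1-yl]tri(propan-2-yl)silane | CC(C)[Si](C(C)C)(C(C)C)C#C[C@H](C)CC[C@H](C=C)C(C)(C)[C@@H](C)CCI | intermediate
17 | {(3R)-3-methyl-5-[(1R,3S)-2,2,3-trimethyl-6-methylidenecyclohexyl]pent-1-yn-1-yl}tri(propan-2-yl)silane | CC(C)[Si](C(C)C)(C(C)C)C#C[C@H](C)CC[C@@H]1C(=C)CC[C@H](C)C1(C)C | intermediate
18 | (1R,3S)-2,2,3-trimethyl-6-methylidene-1-[(3R)-3-methylpent-4-yn-1-yl]cyclohexane | C#C[C@H](C)CC[C@@H]1C(=C)CC[C@H](C)C1(C)C | intermediate
19 | (2E,6E)-farnesol | OC/C=C(\C)CC/C=C(\C)CCC=C(C)C | starting material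
20 | (2E,6E)-farnesyl acetate | CC(=O)OC/C=C(\C)CC/C=C(\C)CCC=C(C)C | intermediate
21 | (2E,6E,10E)-12-hydroxy-3,7,11-trimethyldodeca-2,6,10-trien-1-yl acetate | CC(=O)OC/C=C(\C)CC/C=C(\C)CC/C=C(\C)CO | intermediate
22 | (2E,6E,10E)-12-chloro-3,7,11-trimethyldodeca-2,6,10-trien-1-yl acetate | CC(=O)OC/C=C(\C)CC/C=C(\C)CC/C=C(\C)CCl | intermediate
23 | (2E,6E,10S)-3,7,10,11-tetramethyldodeca-2,6,11-trien-1-yl acetate | CC(=O)OC/C=C(\C)CC/C=C(\C)CC[C@H](C)C(C)=C | intermediate
24 | (2E,6E,10S)-3,7,10,11-tetramethyldodeca-2,6,11-trien-1-ol | OC/C=C(\C)CC/C=C(\C)CC[C@H](C)C(C)=C | intermediate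
25 | diethyl (2E,6E,10S)-3,7,10,11-tetramethyldodeca-2,6,11-trien-1-yl phosphate | CCOP(=O)(OCC)OC/C=C(\C)CC/C=C(\C)CC[C@H](C)C(C)=C | intermediate
26 | (E)-alkenyl(diisobutyl)alane from 18, not isolated | CC(C)C[Al](CC(C)C)/C=C/[C@H](C)CC[C@@H]1C(=C)CC[C@H](C)C1(C)C | intermediate
27 | target hydrocarbon CNP0293684.4 (C32H54) | C=C[C@@](C)(/C=C/[C@H](C)CC[C@@H]1C(=C)CC[C@H](C)C1(C)C)CC/C=C(\C)CC[C@H](C)C(=C)C | target

**Count and risks**

Total step count: 18. Longest linear sequence: 12 (steps 1–11 and 18).

Steps most likely to fail: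

1. Step 10 (key step). The C5' radical may abstract the allylic hydrogen on C1' (1,5-hydrogen transfer) or be reduced before it cyclises, and hydridocobalt may move the new double bond into the ring. The fallback replaces the radical closure by a two-electron cross-coupling that forms the same C5'–C6' bond. It sets out from iodide 16: Wacker oxidation of the vinyl group (PdCl2, CuCl, O2, DMF/H2O) should give the methyl ketone F1. Kinetic enolisation on the methyl side (KN(SiMe3)2, PhNTf2, −78 °C) should give the enol triflate F2. Zinc insertion into the primary iodide (Zn dust, DMA) would give the alkylzinc iodide F3, and intramolecular Negishi coupling (Pd(PPh3)4, THF, 50 °C) would return to 17.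

2. Step 18. Alkenyl transfer to the hindered γ-carbon may give way to direct SN2 attack or show poor facial selectivity at the quaternary centre, and hydroalumination may be incomplete or unselective. The fallback sets out from alkyne 18 and phosphate 25 and forms the C(sp)–C(sp3) bond first, leaving the alkene geometry to a later reduction. Alumination of 18 (i-Bu2AlH, Et3N cat.) would give the alkynyl(diisobutyl)alane F4. The same carbene–copper-catalysed SN2' substitution on 25, now with a small linear nucleophile, should give the 1,4-enyne F5. Dissolving-metal reduction (Na, NH3, t-BuOH, THF, −78 °C) of the internal alkyne would give the E-alkene and so the target 27.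

3. Step 4. The hindered tetrasubstituted ketene acetal may give the linear ester or low enantioselectivity, and any Z-carbonate carried from the metathesis would make this worse. The fallback sets out from 5 and replaces catalyst control by chirality transfer in a [3,3]-sigmatropic rearrangement. Cross-metathesis of 5 with commercial (S)-but-3-en-2-ol would give the (2S,3E)-allylic alcohol F6. Acylation (isobutyryl chloride, pyridine) would give the isobutyrate F7. Ireland–Claisen rearrangement (LiN(i-Pr)2, Me3SiCl, THF, −78 °C → rt) through a chair with the carbinol methyl equatorial should give the acid F8 with C1' set, and methylation (Me3SiCHN2) its methyl ester F9. Ethenolysis (second-generation Hoveyda–Grubbs catalyst, ethylene) would cut the propenyl group back to vinyl and return to 9.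

**Further compounds**

F1 | step 10 | (3R,4? open chain) methyl ketone from Wacker oxidation of 16: 3-[(1R-configured C1') acetyl] iodide, (3R,6R,8S)-series | CC(C)[Si](C(C)C)(C(C)C)C#C[C@H](C)CC[C@H](C(C)=O)C(C)(C)[C@@H](C)CCI
F2 | step 10 | enol triflate of F1 | CC(C)[Si](C(C)C)(C(C)C)C#C[C@H](C)CC[C@H](C(=C)OS(=O)(=O)C(F)(F)F)C(C)(C)[C@@H](C)CCI
F3 | step 10 | alkylzinc iodide from F2 | CC(C)[Si](C(C)C)(C(C)C)C#C[C@H](C)CC[C@H](C(=C)OS(=O)(=O)C(F)(F)F)C(C)(C)[C@@H](C)CC[Zn]I
F4 | step 18 | alkynyl(diisobutyl)alane from 18 | CC(C)C[Al](CC(C)C)C#C[C@H](C)CC[C@@H]1C(=C)CC[C@H](C)C1(C)C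
F5 | step 18 | 1,4-enyne with the quaternary centre in place | C=C[C@@](C)(C#C[C@H](C)CC[C@@H]1C(=C)CC[C@H](C)C1(C)C)CC/C=C(\C)CC[C@H](C)C(=C)C
F6 | step 4 | (2S,3E,7R)-7-methyl-9-[tri(propan-2-yl)silyl]non-3-en-8-yn-2-ol | C[C@H](O)/C=C/CC[C@@H](C)C#C[Si](C(C)C)(C(C)C)C(C)C
F7 | step 4 | isobutyrate of F6 | CC(C)C(=O)O[C@@H](C)/C=C/CC[C@@H](C)C#C[Si](C(C)C)(C(C)C)C(C)C
F8 | step 4 | (3R,6R)-2,2,6-trimethyl-3-[(E)-prop-1-enyl]-8-[tri(propan-2-yl)silyl]oct-7-ynoic acid | OC(=O)C(C)(C)[C@@H](/C=C/C)CC[C@@H](C)C#C[Si](C(C)C)(C(C)C)C(C)C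
F9 | step 4 | methyl ester of F8 | COC(=O)C(C)(C)[C@@H](/C=C/C)CC[C@@H](C)C#C[Si](C(C)C)(C(C)C)C(C)C
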